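Readings and results stem from a simulated flask on assumed constants, and the scatter is random.

**The stop.** The epsilon flask makes 0.141 M of target and then nearly halts, adding 0.00450 M in its last 35.0 min, although 0.6089 M of starting material still stands there. So I look to the partner, the limiting reagent of that flask by charge (0.275 M), of which target accounts for 0.141 M, leaving 0.134 M unexplained.

| flask | starting material | partner | free catalyst | time |
|---|---|---|---|---|
| beta | 0.250 M | 0.275 M | 5.00 × 10⁻⁴ M |  |
| delta | 0.100 M | 0.125 M | 5.00 × 10⁻⁴ M |  |
| epsilon | 0.750 M | 0.275 M | 5.00 × 10⁻⁴ M |  |
| zeta | 0.250 M | 0.275 M | 7.50 × 10⁻⁴ M |  |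
| gamma | 0.250 M | 1.40 M | 5.00 × 10⁻⁴ M | 85 min |

| run | time / min | [starting material] / M |
|---|---|---|
| beta run | 3.4 | 0.2430 |
| beta run | 5.8 | 0.2381 |
| beta run | 9.9 | 0.2303 |
| beta run | 17 | 0.2192 |
| beta run | 29 | 0.1987 |
| beta run | 50 | 0.1730 |
| beta run | 85 | 0.1495 |
| delta run | 3.4 | 0.0967 |
| delta run | 5.8 | 0.0960 |
| delta run | 9.9 | 0.0911 |
| delta run | 17 | 0.0859 |
| delta run | 29 | 0.0777 |
| delta run | 50 | 0.0671 |
| delta run | 85 | 0.0513 |
| epsilon run | 3.4 | 0.7343 |
| epsilon run | 5.8 | 0.7234 |
| epsilon run | 9.9 | 0.7065 |
| epsilon run | 17 | 0.6794 |
| epsilon run | 29 | 0.6450 |
| epsilon run | 50 | 0.6134 |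
| epsilon run | 85 | 0.6089 |
| zeta run | 3.4 | 0.2407 |
| zeta run | 5.8 | 0.2349 |
| zeta run | 9.9 | 0.2243 |
| zeta run | 17 | 0.2070 |
| zeta run | 29 | 0.1828 |
| zeta run | 50 | 0.1506 |
| zeta run | 85 | 0.1336 |

(standard deviation of a reading: 8 × 10⁻⁴ M)

- Overall: starting material + partner -> target, with free catalyst as catalyst.
- Constant volume, constant temperature.
- The analysis sees a species whether free or bound.
- An order is taken over about fifteen percent of the charge, up and down.

- reaction order in [partner] at the outset, round the charge of the beta run, defined at two percent of the starting material turned into target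
- reaction order in [free catalyst] at the outset, round the charge of the beta run, defined at two percent of the starting material turned into target
- starting material in the gamma run at 85 min, as a share of the starting material charged

**Clock or turnover.** Perhaps free catalyst dies with time. But over that same late span the beta flask, with the same catalyst charge, keeps 0.371 of its rate over the first 17 min, and the epsilon flask keeps 0.0310, so a common clock on the catalyst fails. Perhaps each turnover costs extra partner; then the zeta and beta flasks, at equal target made, should keep their early rate ratio of 1.40. Over spans of similar target made, zeta from 29 min to 50 min and beta from 50 min to 85 min, that ratio is 2.28, so the partner seems to go with time. The delta flask, charged lower in both partner and starting material, keeps 0.544 of its early rate, which is a hint and no proof, and on that hint I try the loss as second order in partner, λR², with R the partner concentration.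

**My orders.** Early conversions give order 0.755 in starting material, 0.823 in free catalyst, and, from what delta leaves over, 0.113 in partner. So for now I take the use of partner by turnover, r, as independent of R.

**Break-even level.** With r steady, R falls at r + λR². Loss equals use at R* = √(r/λ), and the target made when R reaches zero is R* arctan(R₀/R*), with R₀ the charge. Epsilon's share 0.513 of its charge asks for R₀/R* near 2.3, so with r = 0.00415 M min⁻¹ the loss constant, the rate of partner loss per squared partner concentration, is λ = 0.290 M⁻¹ min⁻¹.

**The gamma flask.** Its first half-life of partner by loss is 2.46 min, far shorter than the 85 min asked, so the large charge may not last. Beta's early rate 0.00181 M min⁻¹ gives R* = 0.0790 M, the arctangent lies near 1.50, and target reaches 0.118 M. But r falls with starting material. Taken at the mean level with my order, it is 0.00155 M min⁻¹, so my estimate is R* = 0.0730 M, target 0.110 M, and partner ending near 71.0 min. I commit to 56.2% left.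

**The forecast.** It gives order 0.15 in partner, order 0.7 in free catalyst and 47% left in the gamma flask, holding that “gamma should not stall”. We part on that point, since my estimate puts the end of partner in the gamma flask before 85 min.

**The answer.** The simulation gives 54.7% left in the gamma flask at 85 min, with orders 0.054 in partner and 0.78 in free catalyst.

    free catalyst + starting material → catalyst-substrate complex (30.78 M⁻¹ min⁻¹)
    catalyst-substrate complex + partner → loaded catalyst (223.2 M⁻¹ min⁻¹)
    loaded catalyst → target + free catalyst (40.50 min⁻¹)
    2 free catalyst ⇌ resting dimer, settled at all times (1020 M⁻¹)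
    2 partner → lost reagent (0.1332 M⁻¹ min⁻¹)

The apparent order in partner early in the beta flask is 0.054. Gamma's target, 0.113 M, stands at 1.55 times R*. In the delta flask the mean rate to a quarter conversion, reached at 33.8 min, is 7.40 × 10⁻⁴ M min⁻¹, so R* = 0.0505 M and the charge stands at 2.48 times R*, near epsilon's ratio. Epsilon's share then gives an estimated stop for the delta flask at 0.0641 M of target, above the 0.0500 M made by 85.6 min.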